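**Retrosynthetic overview**
1. Target 34 ⇐ acetylation and desilylation of the macrocyclic (2R)-allylic alcohol ⇐ CBS reduction of enone 31 ⇐ Nozaki–Hiyama–Kishi closure of the eleven-membered ring (C1–C2) in iodoalkene–aldehyde 29.
2. Cyclohexene ring ⇐ CuH reductive aldol cyclization and dehydration (C8–C9) of enone–ketone 22 ⇐ key intermolecular aldol addition (C7–C8) of cyclopentyl methyl ketone 18 to (R)-citronellal 19, which brings C2–C7 and the C5 stereocentre.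
3. Ketone 18 ⇐ cyclopentenyl ketone 14 by copper-catalysed conjugate addition (C11, C10); C15–O by Evans hydroxylation; quaternary C14 by CBS reduction and Johnson–Claisen chirality transfer from 1-acetyl-2-methylcyclopentene 1.
4. Ring order: five-membered ring (present in 1) → six-membered ring (step 18) → eleven-membered ring (step 24).

Convention (one line): skeletal locants follow the target SMILES after the exocyclic CH2, i.e. C1 (C=CH2), C2 (CHOAc), C3, C4, C5 (CHMe), C6, C7, C8 (=C9), C9 (Me), C10 (ring-fusion CH), C11 (CH bonded to C1), C12, C13, C14 (quaternary, Me), C15 (CHOH), C16 (CHOH, bonded to C8); the target is 2R,5S,10R,11R,14R,15R,16R; enolates and metal alkoxides are treated as forms of the reactant, not as separate compounds; TBS = tert-butyldimethylsilyl.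

**Step 1**
Reactants: 1 1-acetyl-2-methylcyclopent-1-ene
Product: 2 (1S)-1-(2-methylcyclopent-1-en-1-yl)ethan-1-ol
Conditions: (R)-2-methyl-CBS-oxazaborolidine (0.1 equiv), BH3·SMe2 (0.7 equiv), THF, −20 °C; MeOH quench
Reagents that add atoms: none
Why: Corey–Bakshi–Shibata reduction in which the tetrasubstituted alkenyl group acts as the large substituent, so the (R)-catalyst delivers hydride to give the (S)-carbinol.

**Step 2**
Reactants: 2 (1S)-1-(2-methylcyclopent-1-en-1-yl)ethan-1-ol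
Product: 4 ethyl 2-[(1S,2E)-2-ethylidene-1-methylcyclopentyl]acetate, via mixed ketene acetal 3 (not isolated)
Conditions: MeC(OEt)3 (6 equiv), EtCO2H (0.05 equiv), 140 °C, EtOH distilled off
Reagents that add atoms: triethyl orthoacetate, CC(OCC)(OCC)OCC
Why: Johnson–Claisen rearrangement through a chair transition state with the carbinol methyl equatorial, which transfers the carbinol chirality suprafacially to the new quaternary C14 and gives the E-ethylidene group.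

**Step 3**
Reactants: 4 ethyl 2-[(1S,2E)-2-ethylidene-1-methylcyclopentyl]acetate
Product: 5 2-[(1S,2E)-2-ethylidene-1-methylcyclopentyl]acetic acid
Conditions: LiOH·H2O (3 equiv), THF/MeOH/H2O, 40 °C; then 1 M HCl
Reagents that add atoms: lithium hydroxide, [Li+].[OH-]
Why: Plain ester saponification that touches neither the alkene nor the quaternary centre.

**Step 4**
Reactants: 5 2-[(1S,2E)-2-ethylidene-1-methylcyclopentyl]acetic acid; 6 (4R)-4-benzyl-1,3-oxazolidin-2-one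
Product: 8 (4R)-4-benzyl-3-{[(1S,2E)-2-ethylidene-1-methylcyclopentyl]acetyl}-1,3-oxazolidin-2-one, via mixed pivalic anhydride 7 (not isolated)
Conditions: t-BuCOCl (1.1 equiv), Et3N (2.5 equiv), THF, −20 °C; then LiCl (1.2 equiv) and 6 (1.1 equiv), −20 °C to rt
Reagents that add atoms: none
Why: N-acylation of the Evans auxiliary through the mixed anhydride, which is attacked at the less hindered acyl carbon.

**Step 5**
Reactants: 8 (4R)-4-benzyl-3-{[(1S,2E)-2-ethylidene-1-methylcyclopentyl]acetyl}-1,3-oxazolidin-2-one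
Product: 9 (4R)-4-benzyl-3-{(2R)-2-[(1R,2E)-2-ethylidene-1-methylcyclopentyl]-2-hydroxyacetyl}-1,3-oxazolidin-2-one
Conditions: NaN(SiMe3)2 (1.2 equiv), THF, −78 °C; 2-(benzenesulfonyl)-3-phenyloxaziridine (1.5 equiv), −78 °C; AcOH quench
Reagents that add atoms: 2-(benzenesulfonyl)-3-phenyloxaziridine (Davis reagent), O=S(=O)(c1ccccc1)N1OC1c1ccccc1
Why: Evans–Davis enolate hydroxylation in which the chelated Z-sodium enolate is oxidised on the face opposite the benzyl group, setting C15 as R under auxiliary control.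

**Step 6**
Reactants: 9 (4R)-4-benzyl-3-{(2R)-2-[(1R,2E)-2-ethylidene-1-methylcyclopentyl]-2-hydroxyacetyl}-1,3-oxazolidin-2-one
Product: 10 (2R)-2-[(1R,2E)-2-ethylidene-1-methylcyclopentyl]-2-hydroxy-N-methoxy-N-methylacetamide
Conditions: MeNH(OMe)·HCl (4 equiv), AlMe3 (4 equiv), CH2Cl2, −15 to 0 °C; aq. KNaC4H4O6 work-up
Reagents that add atoms: N,O-dimethylhydroxylamine hydrochloride, CNOC.Cl
Why: Weinreb transamidation by the aluminium amide, directed to the exocyclic carbonyl by the free α-hydroxyl, releases the auxiliary without touching C15.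

**Step 7**
Reactants: 10 (2R)-2-[(1R,2E)-2-ethylidene-1-methylcyclopentyl]-2-hydroxy-N-methoxy-N-methylacetamide
Product: 11 (2R)-2-[(tert-butyldimethylsilyl)oxy]-2-[(1R,2E)-2-ethylidene-1-methylcyclopentyl]-N-methoxy-N-methylacetamide
Conditions: TBSOTf (1.5 equiv), 2,6-lutidine (3 equiv), CH2Cl2, 0 °C
Reagents that add atoms: tert-butyldimethylsilyl trifluoromethanesulfonate, CC(C)(C)[Si](C)(C)OS(=O)(=O)C(F)(F)F
Why: Silyl triflate silylation protects the hindered secondary alcohol under non-epimerising conditions.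

**Step 8**
Reactants: 11 (2R)-2-[(tert-butyldimethylsilyl)oxy]-2-[(1R,2E)-2-ethylidene-1-methylcyclopentyl]-N-methoxy-N-methylacetamide
Product: 12 (2R)-2-[(tert-butyldimethylsilyl)oxy]-2-[(1S)-2-hydroxy-2-(1-hydroxyethyl)-1-methylcyclopentyl]-N-methoxy-N-methylacetamide
Conditions: OsO4 (0.05 equiv), 4-methylmorpholine N-oxide (2 equiv), acetone/H2O (4:1), rt
Reagents that add atoms: 4-methylmorpholine N-oxide, C[N+]1([O-])CCOCC1; water, O
Why: Upjohn dihydroxylation of the only C=C bond, whose two new stereocentres need no control because both are removed in steps 9 and 10.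

**Step 9**
Reactants: 12 (2R)-2-[(tert-butyldimethylsilyl)oxy]-2-[(1S)-2-hydroxy-2-(1-hydroxyethyl)-1-methylcyclopentyl]-N-methoxy-N-methylacetamide
Product: 13 (2R)-2-[(1S)-2-acetyl-2-hydroxy-1-methylcyclopentyl]-2-[(tert-butyldimethylsilyl)oxy]-N-methoxy-N-methylacetamide
Conditions: IBX (2 equiv), DMSO, rt
Reagents that add atoms: none
Why: IBX oxidation converts the secondary alcohol of the 1,2-diol into the ketone without glycol cleavage and leaves the tertiary alcohol.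

**Step 10**
Reactants: 13 (2R)-2-[(1S)-2-acetyl-2-hydroxy-1-methylcyclopentyl]-2-[(tert-butyldimethylsilyl)oxy]-N-methoxy-N-methylacetamide
Product: 14 (2R)-2-[(1R)-2-acetyl-1-methylcyclopent-2-en-1-yl]-2-[(tert-butyldimethylsilyl)oxy]-N-methoxy-N-methylacetamide
Conditions: SOCl2 (2 equiv), pyridine (10 equiv), CH2Cl2, −20 to 0 °C
Reagents that add atoms: none
Why: Chlorosulfite-mediated dehydration of the tertiary α-ketol can only remove a hydrogen from C11 because C14 is quaternary, so the conjugated C10=C11 enone forms regiospecifically.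

**Step 11**
Reactants: 14 (2R)-2-[(1R)-2-acetyl-1-methylcyclopent-2-en-1-yl]-2-[(tert-butyldimethylsilyl)oxy]-N-methoxy-N-methylacetamide
Product: 15 (2R)-2-{(1R,2S,3R)-2-acetyl-1-methyl-3-[1-(trimethylsilyl)ethenyl]cyclopentyl}-2-[(tert-butyldimethylsilyl)oxy]-N-methoxy-N-methylacetamide
Conditions: CH2=C(SiMe3)Br, Mg, THF (gives CH2=C(SiMe3)MgBr, 2.5 equiv); CuBr·SMe2 (0.2 equiv), THF, −78 to −30 °C; then H2O; then DBU (0.2 equiv), CH2Cl2, rt
Reagents that add atoms: (1-bromoethenyl)trimethylsilane, C=C(Br)[Si](C)(C)C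
Why: Copper-catalysed conjugate addition of the Grignard reagent to the enone occurs anti to the bulky C14 side chain (sets C11, nucleophile cis to the C14 methyl), and base equilibration places the acetyl group trans to the bulky silylvinyl group (sets C10, cis to the C15 arm).

**Step 12**
Reactants: 15 (2R)-2-{(1R,2S,3R)-2-acetyl-1-methyl-3-[1-(trimethylsilyl)ethenyl]cyclopentyl}-2-[(tert-butyldimethylsilyl)oxy]-N-methoxy-N-methylacetamide
Product: 16 (2R)-2-[(1R,2S,3R)-2-acetyl-3-(1-iodoethenyl)-1-methylcyclopentyl]-2-[(tert-butyldimethylsilyl)oxy]-N-methoxy-N-methylacetamide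
Conditions: N-iodosuccinimide (1.5 equiv), MeCN/ClCH2CN (4:1), 0 °C to rt, dark
Reagents that add atoms: N-iodosuccinimide, O=C1CCC(=O)N1I
Why: Ipso-iododesilylation of the 1,1-disubstituted vinylsilane (Kishi conditions) gives the 2-iodoalkene while no other alkene is present.

**Step 13**
Reactants: 16 (2R)-2-[(1R,2S,3R)-2-acetyl-3-(1-iodoethenyl)-1-methylcyclopentyl]-2-[(tert-butyldimethylsilyl)oxy]-N-methoxy-N-methylacetamide
Product: 17 (2R)-2-[(tert-butyldimethylsilyl)oxy]-2-[(1R,2S,3R)-3-(1-iodoethenyl)-1-methyl-2-(2-methyl-1,3-dioxolan-2-yl)cyclopentyl]-N-methoxy-N-methylacetamide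
Conditions: Me3SiOCH2CH2OSiMe3 (3 equiv), TMSOTf (0.05 equiv), CH2Cl2, −78 to −20 °C; pyridine quench
Reagents that add atoms: 1,2-bis(trimethylsilyloxy)ethane, C[Si](C)(C)OCCO[Si](C)(C)C
Why: Noyori ketalisation masks the hindered methyl ketone under aprotic conditions that spare the TBS ether and the Weinreb amide.

**Step 14**
Reactants: 17 (2R)-2-[(tert-butyldimethylsilyl)oxy]-2-[(1R,2S,3R)-3-(1-iodoethenyl)-1-methyl-2-(2-methyl-1,3-dioxolan-2-yl)cyclopentyl]-N-methoxy-N-methylacetamide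
Product: 18 (1R)-1-[(tert-butyldimethylsilyl)oxy]-1-[(1R,2S,3R)-3-(1-iodoethenyl)-1-methyl-2-(2-methyl-1,3-dioxolan-2-yl)cyclopentyl]propan-2-one
Conditions: MeMgBr (4 equiv), THF, 0 °C to rt; then H2O
Reagents that add atoms: methylmagnesium bromide, C[Mg]Br
Why: Weinreb ketone synthesis stops at the methyl ketone because the chelated tetrahedral adduct survives until work-up.

**Step 15**
Reactants: 18 (1R)-1-[(tert-butyldimethylsilyl)oxy]-1-[(1R,2S,3R)-3-(1-iodoethenyl)-1-methyl-2-(2-methyl-1,3-dioxolan-2-yl)cyclopentyl]propan-2-one; 19 (R)-citronellal [(3R)-3,7-dimethyloct-6-enal]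
Product: 20 (1R,6R)-1-[(tert-butyldimethylsilyl)oxy]-4-hydroxy-1-[(1R,2S,3R)-3-(1-iodoethenyl)-1-methyl-2-(2-methyl-1,3-dioxolan-2-yl)cyclopentyl]-6,10-dimethylundec-9-en-2-one (both C4 epimers)
Conditions: LiN(iPr)2 (1.1 equiv), THF, −78 °C, 45 min; 19 (1.3 equiv), −78 °C; AcOH quench
Reagents that add atoms: none
Why: Intermolecular aldol addition in which kinetic deprotonation occurs only at the methyl group (the other α-carbon is a hindered silyloxy methine) and the enolate adds to the aldehyde to form the C7–C8 bond that joins the two fragments, the new carbinol centre being removed in step 16.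

**Step 16**
Reactants: 20 (1R,6R)-1-[(tert-butyldimethylsilyl)oxy]-4-hydroxy-1-[(1R,2S,3R)-3-(1-iodoethenyl)-1-methyl-2-(2-methyl-1,3-dioxolan-2-yl)cyclopentyl]-6,10-dimethylundec-9-en-2-one
Product: 21 (1R,3E,6R)-1-[(tert-butyldimethylsilyl)oxy]-1-[(1R,2S,3R)-3-(1-iodoethenyl)-1-methyl-2-(2-methyl-1,3-dioxolan-2-yl)cyclopentyl]-6,10-dimethylundeca-3,9-dien-2-one
Conditions: MsCl (1.5 equiv), Et3N (5 equiv), CH2Cl2, 0 °C to rt
Reagents that add atoms: none
Why: Mesylation followed by E1cB elimination completes the aldol condensation and gives the E-enone.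

**Step 17**
Reactants: 21 (1R,3E,6R)-1-[(tert-butyldimethylsilyl)oxy]-1-[(1R,2S,3R)-3-(1-iodoethenyl)-1-methyl-2-(2-methyl-1,3-dioxolan-2-yl)cyclopentyl]-6,10-dimethylundeca-3,9-dien-2-one
Product: 22 (1R,3E,6R)-1-[(1R,2S,3R)-2-acetyl-3-(1-iodoethenyl)-1-methylcyclopentyl]-1-[(tert-butyldimethylsilyl)oxy]-6,10-dimethylundeca-3,9-dien-2-one
Conditions: pyridinium p-toluenesulfonate (0.3 equiv), acetone/H2O (9:1), 50 °C
Reagents that add atoms: water, O
Why: Mild acid-catalysed ketal hydrolysis frees the C9 methyl ketone while the secondary TBS ether and the enone survive.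

**Step 18**
Reactants: 22 (1R,3E,6R)-1-[(1R,2S,3R)-2-acetyl-3-(1-iodoethenyl)-1-methylcyclopentyl]-1-[(tert-butyldimethylsilyl)oxy]-6,10-dimethylundeca-3,9-dien-2-one
Product: 23 (1R,3aR,4R,7aS)-4-[(tert-butyldimethylsilyl)oxy]-6-[(3R)-3,7-dimethyloct-6-en-1-yl]-7-hydroxy-1-(1-iodoethenyl)-3a,7-dimethyloctahydro-5H-inden-5-one (C6/C7 epimers)
Conditions: [(Ph3P)CuH]6 (Stryker's reagent, 0.4 equiv), toluene, −40 to 0 °C; then H2O
Reagents that add atoms: none
Why: Reductive aldol cyclization in which CuH 1,4-reduction gives a copper enolate regiodefined at C8 that adds to the cis-disposed C9 ketone, closing the six-membered ring with a cis ring fusion fixed by the cis arms on the cyclopentane, while the C8/C9 centres are removed in step 19.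

**Step 19**
Reactants: 23 (1R,3aR,4R,7aS)-4-[(tert-butyldimethylsilyl)oxy]-6-[(3R)-3,7-dimethyloct-6-en-1-yl]-7-hydroxy-1-(1-iodoethenyl)-3a,7-dimethyloctahydro-5H-inden-5-one
Product: 24 (1R,3aR,4R,7aR)-4-[(tert-butyldimethylsilyl)oxy]-6-[(3R)-3,7-dimethyloct-6-en-1-yl]-1-(1-iodoethenyl)-3a,7-dimethyl-1,2,3,3a,4,7a-hexahydro-5H-inden-5-one
Conditions: MsCl (2 equiv), Et3N (6 equiv), 4-dimethylaminopyridine (0.1 equiv), CH2Cl2, 0 °C to rt
Reagents that add atoms: none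
Why: E1cB dehydration of the tertiary aldol through its mesylate removes the acidic C8 hydrogen and gives the conjugated tetrasubstituted C8=C9 enone.

**Step 20**
Reactants: 24 (1R,3aR,4R,7aR)-4-[(tert-butyldimethylsilyl)oxy]-6-[(3R)-3,7-dimethyloct-6-en-1-yl]-1-(1-iodoethenyl)-3a,7-dimethyl-1,2,3,3a,4,7a-hexahydro-5H-inden-5-one
Product: 25 (1R,3aR,4R,7aR)-6-[(3R)-3,7-dimethyloct-6-en-1-yl]-4-hydroxy-1-(1-iodoethenyl)-3a,7-dimethyl-1,2,3,3a,4,7a-hexahydro-5H-inden-5-one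
Conditions: HF·pyridine, pyridine, THF, 0 °C to rt
Reagents that add atoms: none
Why: Buffered fluoride desilylation frees the C15 hydroxyl needed to direct the next reduction.

**Step 21**
Reactants: 25 (1R,3aR,4R,7aR)-6-[(3R)-3,7-dimethyloct-6-en-1-yl]-4-hydroxy-1-(1-iodoethenyl)-3a,7-dimethyl-1,2,3,3a,4,7a-hexahydro-5H-inden-5-one
Product: 26 (1R,3aR,4R,5R,7aR)-6-[(3R)-3,7-dimethyloct-6-en-1-yl]-1-(1-iodoethenyl)-3a,7-dimethyl-2,3,3a,4,5,7a-hexahydro-1H-indene-4,5-diol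
Conditions: Me4NBH(OAc)3 (5 equiv), MeCN/AcOH (1:1), −30 to 0 °C; aq. KNaC4H4O6 work-up
Reagents that add atoms: none
Why: Evans–Saksena hydroxyl-directed 1,2-reduction in which the C15 alkoxyborohydride delivers hydride intramolecularly to the same face of the C16 carbonyl, so the new C16 hydroxyl is trans to the C15 hydroxyl (16R).

**Step 22**
Reactants: 26 (1R,3aR,4R,5R,7aR)-6-[(3R)-3,7-dimethyloct-6-en-1-yl]-1-(1-iodoethenyl)-3a,7-dimethyl-2,3,3a,4,5,7a-hexahydro-1H-indene-4,5-diol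
Product: 27 (1R,3aR,4R,5R,7aR)-4,5-bis[(tert-butyldimethylsilyl)oxy]-6-[(3R)-3,7-dimethyloct-6-en-1-yl]-1-(1-iodoethenyl)-3a,7-dimethyl-2,3,3a,4,5,7a-hexahydro-1H-indene
Conditions: TBSOTf (3 equiv), 2,6-lutidine (6 equiv), CH2Cl2, −78 to 0 °C
Reagents that add atoms: tert-butyldimethylsilyl trifluoromethanesulfonate, CC(C)(C)[Si](C)(C)OS(=O)(=O)C(F)(F)F
Why: Bis-silylation protects the trans-diol against periodate and the later oxidation.

**Step 23**
Reactants: 27 (1R,3aR,4R,5R,7aR)-4,5-bis[(tert-butyldimethylsilyl)oxy]-6-[(3R)-3,7-dimethyloct-6-en-1-yl]-1-(1-iodoethenyl)-3a,7-dimethyl-2,3,3a,4,5,7a-hexahydro-1H-indene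
Product: 29 (4S)-6-[(1R,3aR,4R,5R,7aR)-4,5-bis[(tert-butyldimethylsilyl)oxy]-1-(1-iodoethenyl)-3a,7-dimethyl-2,3,3a,4,5,7a-hexahydro-1H-inden-6-yl]-4-methylhexanal, via vicinal diol 28 (not isolated)
Conditions: OsO4 (0.02 equiv), NaIO4 (4 equiv), 2,6-lutidine (2 equiv), 1,4-dioxane/H2O (3:1), rt
Reagents that add atoms: sodium periodate, [Na+].[O-]I(=O)(=O)=O; water, O
Why: Lemieux–Johnson cleavage is selective for the unhindered trisubstituted side-chain alkene because the tetrasubstituted ring alkene is shielded by two flanking silyl ethers and the iodoalkene is electron-poor.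

**Step 24**
Reactants: 29 (4S)-6-[(1R,3aR,4R,5R,7aR)-4,5-bis[(tert-butyldimethylsilyl)oxy]-1-(1-iodoethenyl)-3a,7-dimethyl-2,3,3a,4,5,7a-hexahydro-1H-inden-6-yl]-4-methylhexanal
Product: 30 15,16-bis-O-TBS-2-O-deacetyl target skeleton as the mixture of C2 epimers (macrocyclic allylic alcohol)
Conditions: CrCl2 (15 equiv), NiCl2 (0.15 equiv), degassed DMSO, rt, syringe-pump addition of 29 (final 0.002 M); H2O work-up
Reagents that add atoms: none
Why: Intramolecular Nozaki–Hiyama–Kishi reaction in which the alkenyl iodide is converted by nickel catalysis and divalent chromium into an alkenyl species of trivalent chromium that adds chemoselectively to the aldehyde, closing the eleven-membered ring and forming the C1(=CH2)–C2(OH) unit, with the unselective C2 centre corrected in steps 25 and 26.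

**Step 25**
Reactants: 30 macrocyclic allylic alcohol (C2 epimers)
Product: 31 15,16-bis-O-TBS macrocyclic C2 ketone (α-methylene ketone; 5S,10R,11R,14R,15R,16R)
Conditions: Dess–Martin periodinane (1.5 equiv), CH2Cl2, 0 °C to rt
Reagents that add atoms: none
Why: Dess–Martin oxidation converges both C2 epimers into one enone under neutral conditions.

**Step 26**
Reactants: 31 macrocyclic α-methylene ketone
Product: 32 15,16-bis-O-TBS-2-O-deacetyl target, (2R)-alcohol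
Conditions: (S)-2-methyl-CBS-oxazaborolidine (1.0 equiv), catecholborane (2 equiv), toluene, −78 °C; MeOH quench
Reagents that add atoms: none
Why: Corey–Bakshi–Shibata reduction under reagent control, with the α-branched alkenyl group as the large substituent, so the (S)-catalyst gives the (2R)-allylic alcohol by 1,2-reduction.

**Step 27**
Reactants: 32 (2R)-allylic alcohol
Product: 33 15,16-bis-O-TBS ether of the target (2R-acetate)
Conditions: Ac2O (3 equiv), pyridine (6 equiv), 4-dimethylaminopyridine (0.1 equiv), CH2Cl2, rt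
Reagents that add atoms: acetic anhydride, CC(=O)OC(C)=O
Why: Standard nucleophile-catalysed acetylation of the only free hydroxyl with retention at C2.

**Step 28**
Reactants: 33 15,16-bis-O-TBS ether of the target
Product: 34 target CNP0192310.2
Conditions: HF·pyridine, pyridine, THF, 0 °C to rt
Reagents that add atoms: none
Why: Buffered fluoride desilylation removes both silyl ethers without cleaving or migrating the allylic acetate.

**Compound list**
1 | 1-acetyl-2-methylcyclopent-1-ene | CC(=O)C1=C(C)CCC1 | starting material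
2 | (1S)-1-(2-methylcyclopent-1-en-1-yl)ethan-1-ol | C[C@H](O)C1=C(C)CCC1 | intermediate
3 | mixed ketene acetal, 1-ethoxy-1-{[(1S)-1-(2-methylcyclopent-1-en-1-yl)ethyl]oxy}ethene | C=C(OCC)O[C@@H](C)C1=C(C)CCC1 | intermediate (not isolated)
4 | ethyl 2-[(1S,2E)-2-ethylidene-1-methylcyclopentyl]acetate | CCOC(=O)C[C@]1(C)CCC/C1=C\C | intermediate
5 | 2-[(1S,2E)-2-ethylidene-1-methylcyclopentyl]acetic acid | OC(=O)C[C@]1(C)CCC/C1=C\C | intermediate
6 | (4R)-4-benzyl-1,3-oxazolidin-2-one | O=C1N[C@H](Cc2ccccc2)CO1 | starting material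
7 | mixed anhydride of 5 with pivalic acid | CC(C)(C)C(=O)OC(=O)C[C@]1(C)CCC/C1=C\C | intermediate (not isolated)
8 | (4R)-4-benzyl-3-{[(1S,2E)-2-ethylidene-1-methylcyclopentyl]acetyl}-1,3-oxazolidin-2-one | O=C(C[C@]1(C)CCC/C1=C\C)N2[C@H](Cc3ccccc3)COC2=O | intermediate
9 | (4R)-4-benzyl-3-{(2R)-2-[(1R,2E)-2-ethylidene-1-methylcyclopentyl]-2-hydroxyacetyl}-1,3-oxazolidin-2-one | O=C([C@H](O)[C@]1(C)CCC/C1=C\C)N2[C@H](Cc3ccccc3)COC2=O | intermediate
10 | (2R)-2-[(1R,2E)-2-ethylidene-1-methylcyclopentyl]-2-hydroxy-N-methoxy-N-methylacetamide | CON(C)C(=O)[C@H](O)[C@]1(C)CCC/C1=C\C | intermediate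
11 | (2R)-2-[(tert-butyldimethylsilyl)oxy]-2-[(1R,2E)-2-ethylidene-1-methylcyclopentyl]-N-methoxy-N-methylacetamide | CON(C)C(=O)[C@H](O[Si](C)(C)C(C)(C)C)[C@]1(C)CCC/C1=C\C | intermediate
12 | (2R)-2-[(tert-butyldimethylsilyl)oxy]-2-[(1S)-2-hydroxy-2-(1-hydroxyethyl)-1-methylcyclopentyl]-N-methoxy-N-methylacetamide (diastereomers at the two new carbinol carbons) | CON(C)C(=O)[C@H](O[Si](C)(C)C(C)(C)C)[C@]1(C)CCCC1(O)C(C)O | intermediate
13 | (2R)-2-[(1S)-2-acetyl-2-hydroxy-1-methylcyclopentyl]-2-[(tert-butyldimethylsilyl)oxy]-N-methoxy-N-methylacetamide (epimers at the carbinol carbon) | CON(C)C(=O)[C@H](O[Si](C)(C)C(C)(C)C)[C@]1(C)CCCC1(O)C(C)=O | intermediate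
14 | (2R)-2-[(1R)-2-acetyl-1-methylcyclopent-2-en-1-yl]-2-[(tert-butyldimethylsilyl)oxy]-N-methoxy-N-methylacetamide | CON(C)C(=O)[C@H](O[Si](C)(C)C(C)(C)C)[C@]1(C)CCC=C1C(C)=O | intermediate
15 | (2R)-2-{(1R,2S,3R)-2-acetyl-1-methyl-3-[1-(trimethylsilyl)ethenyl]cyclopentyl}-2-[(tert-butyldimethylsilyl)oxy]-N-methoxy-N-methylacetamide | CON(C)C(=O)[C@H](O[Si](C)(C)C(C)(C)C)[C@]1(C)CC[C@@H](C(=C)[Si](C)(C)C)[C@@H]1C(C)=O | intermediate
16 | (2R)-2-[(1R,2S,3R)-2-acetyl-3-(1-iodoethenyl)-1-methylcyclopentyl]-2-[(tert-butyldimethylsilyl)oxy]-N-methoxy-N-methylacetamide | CON(C)C(=O)[C@H](O[Si](C)(C)C(C)(C)C)[C@]1(C)CC[C@@H](C(I)=C)[C@@H]1C(C)=O | intermediate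
17 | (2R)-2-[(tert-butyldimethylsilyl)oxy]-2-[(1R,2S,3R)-3-(1-iodoethenyl)-1-methyl-2-(2-methyl-1,3-dioxolan-2-yl)cyclopentyl]-N-methoxy-N-methylacetamide | CON(C)C(=O)[C@H](O[Si](C)(C)C(C)(C)C)[C@]1(C)CC[C@@H](C(I)=C)[C@@H]1C2(C)OCCO2 | intermediate
18 | (1R)-1-[(tert-butyldimethylsilyl)oxy]-1-[(1R,2S,3R)-3-(1-iodoethenyl)-1-methyl-2-(2-methyl-1,3-dioxolan-2-yl)cyclopentyl]propan-2-one | CC(=O)[C@H](O[Si](C)(C)C(C)(C)C)[C@]1(C)CC[C@@H](C(I)=C)[C@@H]1C2(C)OCCO2 | intermediate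
19 | (R)-citronellal, (3R)-3,7-dimethyloct-6-enal | CC(C)=CCC[C@@H](C)CC=O | starting material
20 | (1R,6R)-1-[(tert-butyldimethylsilyl)oxy]-4-hydroxy-1-[(1R,2S,3R)-3-(1-iodoethenyl)-1-methyl-2-(2-methyl-1,3-dioxolan-2-yl)cyclopentyl]-6,10-dimethylundec-9-en-2-one (C4 epimers) | CC(C)=CCC[C@@H](C)CC(O)CC(=O)[C@H](O[Si](C)(C)C(C)(C)C)[C@]1(C)CC[C@@H](C(I)=C)[C@@H]1C2(C)OCCO2 | intermediate
21 | (1R,3E,6R)-1-[(tert-butyldimethylsilyl)oxy]-1-[(1R,2S,3R)-3-(1-iodoethenyl)-1-methyl-2-(2-methyl-1,3-dioxolan-2-yl)cyclopentyl]-6,10-dimethylundeca-3,9-dien-2-one | CC(C)=CCC[C@@H](C)C/C=C/C(=O)[C@H](O[Si](C)(C)C(C)(C)C)[C@]1(C)CC[C@@H](C(I)=C)[C@@H]1C2(C)OCCO2 | intermediate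
22 | (1R,3E,6R)-1-[(1R,2S,3R)-2-acetyl-3-(1-iodoethenyl)-1-methylcyclopentyl]-1-[(tert-butyldimethylsilyl)oxy]-6,10-dimethylundeca-3,9-dien-2-one | CC(C)=CCC[C@@H](C)C/C=C/C(=O)[C@H](O[Si](C)(C)C(C)(C)C)[C@]1(C)CC[C@@H](C(I)=C)[C@@H]1C(C)=O | intermediate
23 | (1R,3aR,4R,7aS)-4-[(tert-butyldimethylsilyl)oxy]-6-[(3R)-3,7-dimethyloct-6-en-1-yl]-7-hydroxy-1-(1-iodoethenyl)-3a,7-dimethyloctahydro-5H-inden-5-one (cis-fused; C6/C7 epimers) | CC(C)=CCC[C@@H](C)CCC2C(C)(O)[C@H]3[C@H](C(I)=C)CC[C@@]3(C)[C@@H](O[Si](C)(C)C(C)(C)C)C2=O | intermediate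
24 | (1R,3aR,4R,7aR)-4-[(tert-butyldimethylsilyl)oxy]-6-[(3R)-3,7-dimethyloct-6-en-1-yl]-1-(1-iodoethenyl)-3a,7-dimethyl-1,2,3,3a,4,7a-hexahydro-5H-inden-5-one | CC(C)=CCC[C@@H](C)CCC2=C(C)[C@H]3[C@H](C(I)=C)CC[C@@]3(C)[C@@H](O[Si](C)(C)C(C)(C)C)C2=O | intermediate
25 | (1R,3aR,4R,7aR)-6-[(3R)-3,7-dimethyloct-6-en-1-yl]-4-hydroxy-1-(1-iodoethenyl)-3a,7-dimethyl-1,2,3,3a,4,7a-hexahydro-5H-inden-5-one | CC(C)=CCC[C@@H](C)CCC2=C(C)[C@H]3[C@H](C(I)=C)CC[C@@]3(C)[C@@H](O)C2=O | intermediate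
26 | (1R,3aR,4R,5R,7aR)-6-[(3R)-3,7-dimethyloct-6-en-1-yl]-1-(1-iodoethenyl)-3a,7-dimethyl-2,3,3a,4,5,7a-hexahydro-1H-indene-4,5-diol | CC(C)=CCC[C@@H](C)CCC2=C(C)[C@H]3[C@H](C(I)=C)CC[C@@]3(C)[C@@H](O)[C@@H]2O | intermediate
27 | (1R,3aR,4R,5R,7aR)-4,5-bis[(tert-butyldimethylsilyl)oxy]-6-[(3R)-3,7-dimethyloct-6-en-1-yl]-1-(1-iodoethenyl)-3a,7-dimethyl-2,3,3a,4,5,7a-hexahydro-1H-indene | CC(C)=CCC[C@@H](C)CCC2=C(C)[C@H]3[C@H](C(I)=C)CC[C@@]3(C)[C@@H](O[Si](C)(C)C(C)(C)C)[C@@H]2O[Si](C)(C)C(C)(C)C | intermediate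
28 | vicinal diol of 27, side chain (3S)-6,7-dihydroxy-3,7-dimethyloctyl (C6 epimers) | CC(C)(O)C(O)CC[C@@H](C)CCC2=C(C)[C@H]3[C@H](C(I)=C)CC[C@@]3(C)[C@@H](O[Si](C)(C)C(C)(C)C)[C@@H]2O[Si](C)(C)C(C)(C)C | intermediate (not isolated)
29 | (4S)-6-[(1R,3aR,4R,5R,7aR)-4,5-bis[(tert-butyldimethylsilyl)oxy]-1-(1-iodoethenyl)-3a,7-dimethyl-2,3,3a,4,5,7a-hexahydro-1H-inden-6-yl]-4-methylhexanal | O=CCC[C@@H](C)CCC2=C(C)[C@H]3[C@H](C(I)=C)CC[C@@]3(C)[C@@H](O[Si](C)(C)C(C)(C)C)[C@@H]2O[Si](C)(C)C(C)(C)C | intermediate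
30 | 15,16-bis-O-TBS-2-O-deacetyl target skeleton, C2 epimers (5S,10R,11R,14R,15R,16R) | C=C1C(O)CC[C@@H](C)CCC2=C(C)[C@H]3[C@H]1CC[C@@]3(C)[C@@H](O[Si](C)(C)C(C)(C)C)[C@@H]2O[Si](C)(C)C(C)(C)C | intermediate
31 | 15,16-bis-O-TBS macrocyclic C2 ketone with exocyclic C1 methylene (5S,10R,11R,14R,15R,16R) | C=C1C(=O)CC[C@@H](C)CCC2=C(C)[C@H]3[C@H]1CC[C@@]3(C)[C@@H](O[Si](C)(C)C(C)(C)C)[C@@H]2O[Si](C)(C)C(C)(C)C | intermediate
32 | 15,16-bis-O-TBS-2-O-deacetyl target (2R,5S,10R,11R,14R,15R,16R) | C=C1[C@H](O)CC[C@@H](C)CCC2=C(C)[C@H]3[C@H]1CC[C@@]3(C)[C@@H](O[Si](C)(C)C(C)(C)C)[C@@H]2O[Si](C)(C)C(C)(C)C | intermediate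
33 | 15,16-bis-O-TBS ether of the target (2R,5S,10R,11R,14R,15R,16R) | C=C1[C@H](OC(C)=O)CC[C@@H](C)CCC2=C(C)[C@H]3[C@H]1CC[C@@]3(C)[C@@H](O[Si](C)(C)C(C)(C)C)[C@@H]2O[Si](C)(C)C(C)(C)C | intermediate
34 | CNP0192310.2, the (2R,5S,10R,11R,14R,15R,16R) C2 acetate, C15/C16 diol | C=C1[C@H](OC(C)=O)CC[C@@H](C)CCC2=C(C)[C@H]3[C@H]1CC[C@@]3(C)[C@@H](O)[C@@H]2O | target

**Step count and risks**
Total step count: 28. Longest linear sequence: 28 steps (1 → 34); 6 and 19 are purchased.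

The three steps most likely to fail are 11, 18 and 24.

Step 11 (hindered silylvinyl conjugate addition that sets C11 and C10): the fallback sets out from 14 and comes back at 17. A smaller nucleophile is used first, CH2=CHMgBr with CuBr·SMe2 and Me3SiCl in THF at −78 °C, giving (2R)-2-[(1R,2S,3S)-2-acetyl-3-ethenyl-1-methylcyclopentyl]-2-[(tert-butyldimethylsilyl)oxy]-N-methoxy-N-methylacetamide F1. Noyori ketalisation then gives the dioxolane (2R)-2-[(tert-butyldimethylsilyl)oxy]-2-[(1R,2S,3S)-3-ethenyl-1-methyl-2-(2-methyl-1,3-dioxolan-2-yl)cyclopentyl]-N-methoxy-N-methylacetamide F2. Tsuji–Wacker oxidation (PdCl2, CuCl, O2, DMF/H2O) gives the methyl ketone (2R)-2-[(1R,2S,3R)-3-acetyl-1-methyl-2-(2-methyl-1,3-dioxolan-2-yl)cyclopentyl]-2-[(tert-butyldimethylsilyl)oxy]-N-methoxy-N-methylacetamide F3, whose C11 centre can now be equilibrated with K2CO3 in MeOH. Condensation with N2H4·H2O gives the hydrazone (2R)-2-[(tert-butyldimethylsilyl)oxy]-2-[(1R,2S,3R)-3-(1-hydrazinylideneethyl)-1-methyl-2-(2-methyl-1,3-dioxolan-2-yl)cyclopentyl]-N-methoxy-N-methylacetamide F4, and Barton iodination (I2, tetramethylguanidine, THF) returns to vinyl iodide 17.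

Step 18 (copper hydride reductive aldol cyclization in the presence of an alkenyl iodide): the fallback sets out from 22 and comes back at 23. The two events are separated: RhCl(PPh3)3-catalysed 1,4-hydrosilylation with Et3SiH gives the regiodefined silyl enol ether (1R,6R)-1-[(1R,2S,3R)-2-acetyl-3-(1-iodoethenyl)-1-methylcyclopentyl]-1-[(tert-butyldimethylsilyl)oxy]-6,10-dimethyl-2-[(triethylsilyl)oxy]undeca-2,9-diene F5. A TiCl4-promoted intramolecular Mukaiyama aldol addition onto the methyl ketone at −78 °C then gives 23.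

Step 24 (eleven-membered Nozaki–Hiyama–Kishi closure): the fallback sets out from 29 and comes back at 31, so step 25 is skipped. Pinnick oxidation (NaClO2, NaH2PO4, 2-methylbut-2-ene) gives (4S)-6-[(1R,3aR,4R,5R,7aR)-4,5-bis[(tert-butyldimethylsilyl)oxy]-1-(1-iodoethenyl)-3a,7-dimethyl-2,3,3a,4,5,7a-hexahydro-1H-inden-6-yl]-4-methylhexanoic acid F6. Carbodiimide coupling with MeNH(OMe)·HCl gives the Weinreb amide (4S)-6-[(1R,3aR,4R,5R,7aR)-4,5-bis[(tert-butyldimethylsilyl)oxy]-1-(1-iodoethenyl)-3a,7-dimethyl-2,3,3a,4,5,7a-hexahydro-1H-inden-6-yl]-N-methoxy-N,4-dimethylhexanamide F7. Iodine–lithium exchange (t-BuLi, THF, −100 to −40 °C, 0.002 M) followed by intramolecular acylation of the alkenyllithium by the Weinreb amide (Parham-type ring closure) gives enone 31 on work-up.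

**Further compounds**
F1 | step 11 | (2R)-2-[(1R,2S,3S)-2-acetyl-3-ethenyl-1-methylcyclopentyl]-2-[(tert-butyldimethylsilyl)oxy]-N-methoxy-N-methylacetamide | CON(C)C(=O)[C@H](O[Si](C)(C)C(C)(C)C)[C@]1(C)CC[C@@H](C=C)[C@@H]1C(C)=O
F2 | step 11 | (2R)-2-[(tert-butyldimethylsilyl)oxy]-2-[(1R,2S,3S)-3-ethenyl-1-methyl-2-(2-methyl-1,3-dioxolan-2-yl)cyclopentyl]-N-methoxy-N-methylacetamide | CON(C)C(=O)[C@H](O[Si](C)(C)C(C)(C)C)[C@]1(C)CC[C@@H](C=C)[C@@H]1C2(C)OCCO2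
F3 | step 11 | (2R)-2-[(1R,2S,3R)-3-acetyl-1-methyl-2-(2-methyl-1,3-dioxolan-2-yl)cyclopentyl]-2-[(tert-butyldimethylsilyl)oxy]-N-methoxy-N-methylacetamide | CON(C)C(=O)[C@H](O[Si](C)(C)C(C)(C)C)[C@]1(C)CC[C@@H](C(C)=O)[C@@H]1C2(C)OCCO2
F4 | step 11 | (2R)-2-[(tert-butyldimethylsilyl)oxy]-2-[(1R,2S,3R)-3-(1-hydrazinylideneethyl)-1-methyl-2-(2-methyl-1,3-dioxolan-2-yl)cyclopentyl]-N-methoxy-N-methylacetamide | CON(C)C(=O)[C@H](O[Si](C)(C)C(C)(C)C)[C@]1(C)CC[C@@H](C(C)=NN)[C@@H]1C2(C)OCCO2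
F5 | step 18 | (1R,6R)-1-[(1R,2S,3R)-2-acetyl-3-(1-iodoethenyl)-1-methylcyclopentyl]-1-[(tert-butyldimethylsilyl)oxy]-6,10-dimethyl-2-[(triethylsilyl)oxy]undeca-2,9-diene | CC(C)=CCC[C@@H](C)CCC=C(O[Si](CC)(CC)CC)[C@H](O[Si](C)(C)C(C)(C)C)[C@]1(C)CC[C@@H](C(I)=C)[C@@H]1C(C)=O
F6 | step 24 | (4S)-6-[(1R,3aR,4R,5R,7aR)-4,5-bis[(tert-butyldimethylsilyl)oxy]-1-(1-iodoethenyl)-3a,7-dimethyl-2,3,3a,4,5,7a-hexahydro-1H-inden-6-yl]-4-methylhexanoic acid | OC(=O)CC[C@@H](C)CCC2=C(C)[C@H]3[C@H](C(I)=C)CC[C@@]3(C)[C@@H](O[Si](C)(C)C(C)(C)C)[C@@H]2O[Si](C)(C)C(C)(C)C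
F7 | step 24 | (4S)-6-[(1R,3aR,4R,5R,7aR)-4,5-bis[(tert-butyldimethylsilyl)oxy]-1-(1-iodoethenyl)-3a,7-dimethyl-2,3,3a,4,5,7a-hexahydro-1H-inden-6-yl]-N-methoxy-N,4-dimethylhexanamide | CON(C)C(=O)CC[C@@H](C)CCC2=C(C)[C@H]3[C@H](C(I)=C)CC[C@@]3(C)[C@@H](O[Si](C)(C)C(C)(C)C)[C@@H]2O[Si](C)(C)C(C)(C)C
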